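The data are calculated for substances that don't exist.

Matter cannot leave a closed flask, yet at 120 s the amber run shows product and substrate together at 57.5 % of the charge, so a second route takes substrate to something the analysis does not read.

in all of them: substrate 32 mM

|  | enzyme | remark | time |
|---|---|---|---|
| amber | 10 µM | run made earlier |  |
| south-east | 16 µM |  | 4.0 min |
| west | 19 µM |  | 4.0 min |
| north-east | 23 µM |  | 4.0 min |

- amber (time / s: product / %, substrate / %): 10.0: 8.1, 74.2; 30.0: 22.8, 43.3; 60.0: 39.8, 19.9; 80.0: 47.6, 11.4; 120: 53.6, 3.9

(scatter of a reading: 0.5 percentage points)

- the analysis behind the earlier runs scatters by 0.5 percentage points, standard deviation
- no earlier run changes the charge of enzyme; that part of a forecast is a guess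

1. which of these there is most of at the end, counted by the substrate in it, south-east (product / substrate)
2. which of these there is most of at the end, counted by the substrate in it, west (product / substrate)
3. which of these there is most of at the end, counted by the substrate in it, north-east (product / substrate)
4. the largest of these amounts at the end, in percent of the substrate charged, south-east
5. the largest of these amounts at the end, in percent of the substrate charged, west
6. the largest of these amounts at the end, in percent of the substrate charged, north-east

Call the branching odds, a selectivity factor in the integrated sense, the product made per unit of substrate lost to the unread route. Read at the last amber point, with that point's scatter, they stand at 1.26. The zero of the scale is the symmetric split, odds of 1, where each route takes the same share.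

Two chemists dispute what more enzyme does. The first says it hurries the flask and leaves the split alone, so each new flask keeps the amber odds and ends near 55.8 % product. The second says enzyme pays the product route and not the other, so at a given [substrate] the ratio of the two rates grows in step with the charge. The end odds sum that ratio over the whole run, so scaling them by the charge as well is a rough shortcut of my own. With that shortcut south-east has odds of 2.02 and 66.9 % product, west 2.40 and 70.6 %, north-east 2.90 and 74.4 %. The amber run cannot separate them, since no earlier run changes the enzyme. This reckoning takes the second side.

The forecast takes the same side by a different route, a hand integration of the selectivity, and its numbers differ slightly from the odds figures: product at 66 % in south-east, product at 69 % in west, product at 72 % in north-east. Its ground: “I assume the product route scales with enzyme and the side route is uncatalysed”.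

The flasks give product at 66.7 % in south-east, product at 69.8 % in west and product at 73.1 % in north-east, so the split moves with enzyme and the second chemist wins. The first chemist's view holds where the step to homo dimer is missing: there north-east and south-east end 0.02 percentage points apart.

    substrate + enzyme → product + enzyme, rate k1*[substrate]*[enzyme]/(1 + ([substrate]/Km1) + ([substrate]/Ksi1)^2) (0.0610 M, 23.0 mM, k = 2600 M⁻¹ s⁻¹)
    2 substrate → homo dimer (k = 0.370 M⁻¹ s⁻¹)

Counting homo dimer by the substrate it holds, the end odds are 2.00 in south-east against 2.02 reckoned, and 2.72 in north-east against 2.90.

On the neighbour flask, south-east with 0.064 mM of enzyme, the odds reckon to 8.07, or 89.0 % product. The computed flask gives 87.0 % product and 13.0 % homo dimer.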